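## Structural features

The target is a 2,3,4-trisubstituted oxolane (O1, C2–C5). C2 carries a 3,4,5-trimethoxyphenyl ring, C3 a hydroxymethyl group, C4 a secondary benzylic carbinol carbon bearing a 3,4-dimethoxyphenyl ring, and C5 is an unsubstituted CH2. Four stereocentres stand in a row (C2, C3, C4, carbinol carbon). The ring is 2,3-trans and 3,4-trans (2R,3S,4R). The carbinol carbon is S, so that the carbinol oxygen and C3 are syn when the chain C5–C4–carbinol carbon–aryl is drawn as a zigzag. Both benzylic C–O bonds (C2–O1 and the carbinol C–OH) sit on electron-rich rings, so acid can ionise them (epimerisation at C2, dehydration, or closure to an isomeric oxolane), and strong oxidants and hydrogenolysis are also excluded. The two primary carbons (C5 and the hydroxymethyl carbon on C3) are alike and must be told apart in any ring closure. The real difficulty is the exocyclic carbinol stereocentre, which must be related to C4, together with the absolute configuration at C2/C3; the trans,trans ring pattern itself is the thermodynamically preferred one. The key step uses two facts: C2 bears both O1 and the C2–C3 bond (the pattern an aldehyde allylation leaves), and C4 carries two one-carbon branches (C5 and the carbinol carbon) that can be carried as the carbonyl and the exocyclic methylene of a 3-methylidene-oxolan-2-one whose ring oxygen is O1.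

## Logic of the disconnections

Atom labels are those of the target oxolane.

21 from 20: the Si–O bond on the C3 hydroxymethyl oxygen is the last bond cut. This oxygen must stay masked until the ring exists, because otherwise the carbinol oxygen could close a five-membered ring onto the wrong primary carbon. Nothing is gained in skeleton. The demand is a fluoride cleavage that leaves both benzylic C–O bonds alone.

20 from 18 (through 19): the O1–C5 bond is cut. C5 is the only ring carbon without a stereocentre, so an SN2 closure there changes no configuration and O1 stays on C2 throughout. The ring becomes an acyclic chain with three free hydroxyls. The forward step must activate the primary hydroxyl selectively and close 5-exo-tet before the carbinol alkoxide can interfere.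

18 from 17: C5 is raised to the carboxyl level and tied back to the C2 oxygen. This makes C4 a carbonyl α-carbon and places the carbinol oxygen β to a carbonyl. The demand is a hydride reduction that does not cleave the aldol unit.

17 from 16: the carbinol C–H bond is cut (alcohol to ketone). With C4 between two carbonyls its configuration becomes thermodynamic (trans to the C3 substituent), and the 1,3-dicarbonyl unit can chelate. Two stereocentres thus become consequences of C3. The demand is hydride delivery from the face of the chelated ketone that is flanked by the C4 hydrogen.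

16 from 15 from 13: the C–O bond at the carbinol carbon is removed, leaving a C4=C double bond. Oxygen β to a carbonyl is the polarity of a conjugate addition (boryl, then oxidation). The stereochemistry of this hydration does not matter, because 16 erases it; only reactivity of a trisubstituted enoate is demanded.

13 from 10 and 12 (12 from 11): the bond between the carbinol carbon and its aryl ring is cut. The terminal carbon of an exocyclic methylene is where an aryl–palladium species adds. This removes one aromatic ring and leaves a small lactone. The demand is β-hydride elimination toward the benzylic side, not into the ring.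

10 from 7 and 8 (through 9): C2–C3 and the acyl C5–O1 bond are cut together. This is the disconnection that carries the strategy. It removes the ring and both ring stereocentres that must be made absolute, and leaves an aldehyde and an allylboronate. The forward step needs a geometrically pure alkene in 7 (for 2,3-trans) and control of the aldehyde face (for 2R).

7 from 4 and 5 (through 6), 4 from 1 and 2 (through 3): the bond between C4 and the future carbinol carbon is cut, then the C4–C5 bond. A syn hydrometalation of an alkyne fixes the alkene geometry by mechanism. Four simple one- to three-carbon pieces remain. The demand is 1,4- rather than 1,2-delivery of hydride and alkylation on carbon with retention.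

## Other disconnections considered

Alternative 1: The cut is C3–C4. Forward, the acyclic ether A1 (C2 and the O1–C5 link already present) would be converted into its bis-silyl enol derivative and oxidised with (NH4)2Ce(NO3)6, joining the ester α-carbon to the ketone α-carbon to give A2.
- In its favour: both new centres are α to carbonyls and settle to all-trans. C5 is already a CH2, so no lactone has to be opened and reclosed. Only a ketone and an ester reduction remain. On step count after the key step (about two against eight) and on total length (roughly seven against eleven) it is better than the chosen plan.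
- Against it: A1 is a β-alkoxy ester, so enolisation at the ester α-carbon invites E1cB loss of the whole phenacyloxy unit. An ester is not enolised by a silyl triflate and an amine, so a stronger base and hence that elimination cannot be avoided. Tetravalent cerium oxidises electron-rich benzylic ethers, and C2–H of A1 is exactly such a position. C2 must be made enantiopure beforehand by a separate asymmetric step followed by an awkward O-alkylation of a β-hydroxy ester.
- Comparison: the ring stereochemistry is equal (thermodynamic here, stereospecific chair in the chosen plan). The carbinol is weaker here, since the ketone of A2 has no 1,3-dicarbonyl partner for chelation. The mechanism (radical-cation coupling next to two oxidisable arenes) is less predictable than a closed allylboration.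

Alternative 2: The cuts are O1–C5, C3–C4 and the C–O bond of the hydroxymethyl group. Forward, the lithium alkoxide of A3 would add to the acrylate A4, [Cp2Fe]PF6 would oxidise the resulting enolate, the radical would close 5-exo onto the vinyl group and the nitroxyl would trap the primary radical, giving A5.
- In its favour: three bonds form in one flask. The absolute configuration comes from A3, an easily made enantiopure allylic alcohol. C5 arrives as CH2 and the hydroxymethyl oxygen is installed directly; on both points it is better than the chosen plan. The 2,3-trans relation follows from a chair-like 5-exo transition state with the aryl group equatorial.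
- Against it: A4 is a methylene β-keto ester that dimerises and polymerises readily. The oxa-Michael addition of a hindered benzylic alkoxide is reversible. C4 ends quaternary, so the tert-butyl ester must be removed under acid (a risk to the C2–O1 bond) and decarboxylated. The ketone is then reduced without the second carbonyl, so the carbinol is set with less control than in the chosen plan. The N–O bond needs its own cleavage.
- Comparison: the step count is about equal (nine to ten). Diastereoselectivity in the radical closure is normally lower than in a stereospecific allylboration. Enantiocontrol is the equal or the better of the chosen plan, because it is bought with a reliable asymmetric synthesis of A3.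

Alternative 3: The cuts are O1–C2 and C3–C4. Forward, under a diarylprolinol silyl ether the hydroxyl of A7 would add to the iminium ion of A6, and the enamine would then add 5-exo to the nitroalkene, giving A8.
- In its favour: a catalytic asymmetric step sets all three ring stereocentres from achiral pieces. The shielding model of the catalyst is well understood, so on enantiocontrol it is the equal or the better of a phosphoric acid acting on an ester-deactivated boronate. C5 is a CH2 from the start, and the aldehyde on C3 needs only one reduction.
- Against it: addition of a primary aliphatic alcohol to an iminium ion is reversible and slow, and the electron-rich A6 gives a poorly electrophilic iminium. A7 is an α-aryl, trisubstituted nitroalkene that is a sluggish acceptor and not trivial to make. The nitro group must be turned into the carbinol by a Nef reaction (oxidising or strongly acidic conditions next to two electron-rich rings) and a ketone reduction with no strong control element.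
- Comparison: on step count it would be shorter (about seven to eight). On the carbinol stereocentre and on the reliability of each individual step the chosen plan is stronger.

Key step: step 3

Remarks on the chemistry (assumptions and corrections made in planning):
- Compounds 1, 2, 5, 8, 11 and the phosphoric acid (R)-TRIP [(R)-3,3′-bis(2,4,6-triisopropylphenyl)-1,1′-binaphthyl-2,2′-diyl hydrogen phosphate] are taken as catalogue items.
- An entry to the allylboronate by copper-catalysed SN2′ borylation of a Morita–Baylis–Hillman acetate is not used. With acrylate esters that elimination is expected to put the β-substituent cis to CH2B (the E ester). Through the chair this gives the syn adduct and the 2,3-cis lactone. The isomer needed has the silyloxymethyl group trans to CH2B (Z) and is made by syn hydroalumination of an ynoate.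
- tert-Butyldiphenylsilyl (TBDPS) is used on the C3 hydroxymethyl oxygen. It withstands the acid and the methanol of the lactonisation and migrates less readily under base than a tert-butyldimethylsilyl group.
- A conjugate borylation that ends with protonation at C4 cannot be trusted for 3,4-trans, since proton delivery anti to the C3 substituent places the side chain cis. C4 and the carbinol carbon are therefore set through the β-keto lactone 16.
- The sense of induction of (R)-TRIP is assigned by analogy with its allyl- and crotylboronate additions to aryl aldehydes (Re face). If it proves opposite, the (S)-acid is used and nothing else changes.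

## Route

Step 1
Reactants: 1 tert-butyl(diphenyl)(prop-2-yn-1-yloxy)silane; 2 methyl chloroformate
Product: 4 methyl 4-(tert-butyldiphenylsilyloxy)but-2-ynoate, via lithium acetylide 3 (not isolated)
Conditions: n-BuLi, THF, −78 °C; then 2, −78 to 0 °C
Reagents that add atoms: none
Why: Deprotonation of the terminal alkyne and C-acylation of the lithium acetylide by a chloroformate is a standard ynoate synthesis; the silyl ether is inert at low temperature and no stereocentre is involved.

Step 2
Reactants: 4 methyl 4-(tert-butyldiphenylsilyloxy)but-2-ynoate; 5 2-(iodomethyl)-4,4,5,5-tetramethyl-1,3,2-dioxaborolane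
Product: 7 methyl (Z)-4-(tert-butyldiphenylsilyloxy)-2-[(4,4,5,5-tetramethyl-1,3,2-dioxaborolan-2-yl)methyl]but-2-enoate, via alkenylalane 6 (not isolated)
Conditions: i-Bu2AlH, HMPA, THF, 0 °C; then 5, 0 °C to rt
Reagents that add atoms: none
Why: The i-Bu2AlH–HMPA complex adds hydride 1,4 to the ynoate (conjugate hydroalumination) with H and Al cis, and C-alkylation of the α-aluminated enoate by the iodomethylboronate with retention leaves CH2B cis to the vinyl hydrogen and the silyloxymethyl group cis to the ester, i.e. the (Z)-alkene; this hydroalumination–alkylation is the established route to 3-substituted 2-(alkoxycarbonyl)allylboronates.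

Step 3
Reactants: 7 methyl (Z)-4-(tert-butyldiphenylsilyloxy)-2-[(4,4,5,5-tetramethyl-1,3,2-dioxaborolan-2-yl)methyl]but-2-enoate; 8 3,4,5-trimethoxybenzaldehyde
Product: 10 (4S,5R)-4-[(tert-butyldiphenylsilyloxy)methyl]-3-methylidene-5-(3,4,5-trimethoxyphenyl)oxolan-2-one, via homoallylic borate 9 (not isolated)
Conditions: (R)-TRIP (10 mol%), 4 Å MS, toluene, 0 °C to rt; then p-TsOH·H2O (10 mol%), rt
Reagents that add atoms: none
Why: The boronate adds to the aldehyde through a closed six-membered chair in which boron binds the carbonyl oxygen and the γ-carbon forms the C2–C3 bond with allylic transposition, leaving the 2-methylidene ester 9, whose boron-bound oxygen (O1) then displaces methoxide from the ester. The closest known reaction types are the chiral phosphoric acid-catalysed allyl- and crotylboration of aryl aldehydes with pinacol boronates and the allylboration–lactonisation of 2-(alkoxycarbonyl)allylboronates. The one ring formed, the lactone, closes 5-exo-trig by attack of O1 on the ester carbonyl (the later C5). The relative configuration is set by the alkene geometry of 7: the silyloxymethyl group is trans to CH2B and so pseudo-equatorial, the aryl group of the aldehyde is equatorial too, which gives the anti adduct and hence the 2,3-trans lactone (C3 becomes S once C2 is R). The absolute configuration at C2 is set by the catalyst, whose acidic proton binds the pseudo-axial boronate oxygen while the phosphoryl oxygen holds the formyl hydrogen, so that the (R)-acid should expose the Re face of the aldehyde (2R). The step needs anti over syn selectivity, secured by the geometric purity of 7, and Re over Si selectivity, secured by the catalyst and helped by the expected absence of an uncatalysed background reaction of this ester-deactivated boronate at room temperature. Should the benzylic C2–O1 bond ionise during the acid phase, reclosure to the more stable trans lactone would restore 2R from the intact C3 centre, so the lactonisation should not erode the result. The TBDPS ether tolerates the sulfonic acid and the methanol that is released.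

Step 4
Reactants: 11 3,4-dimethoxyaniline
Product: 12 3,4-dimethoxybenzenediazonium tetrafluoroborate
Conditions: NaNO2, aq. HBF4, H2O, 0 °C
Reagents that add atoms: sodium nitrite, [Na+].[O-]N=O; tetrafluoroboric acid, [H+].F[B-](F)(F)F
Why: Diazotisation of an aniline in tetrafluoroboric acid is standard; the electron-rich diazonium tetrafluoroborate precipitates and can be stored cold.

Step 5
Reactants: 10 (4S,5R)-4-[(tert-butyldiphenylsilyloxy)methyl]-3-methylidene-5-(3,4,5-trimethoxyphenyl)oxolan-2-one; 12 3,4-dimethoxybenzenediazonium tetrafluoroborate
Product: 13 (3E,4S,5R)-4-[(tert-butyldiphenylsilyloxy)methyl]-3-[(3,4-dimethoxyphenyl)methylidene]-5-(3,4,5-trimethoxyphenyl)oxolan-2-one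
Conditions: Pd(OAc)2 (5 mol%), NaOAc, MeCN, rt to 40 °C
Reagents that add atoms: none
Why: Heck–Matsuda arylation: the cationic arylpalladium species formed from zerovalent palladium and the diazonium salt adds aryl to the unsubstituted methylene carbon, and syn β-hydride elimination from the new benzylic CH2 gives the conjugated benzylidene lactone; the mild, phosphine-free conditions with acetate buffer spare the silyl ether and the C2 and C3 stereocentres, and the alkene geometry is not critical because the carbinol carbon later passes through a ketone.

Step 6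
Reactants: 13 (3E,4S,5R)-4-[(tert-butyldiphenylsilyloxy)methyl]-3-[(3,4-dimethoxyphenyl)methylidene]-5-(3,4,5-trimethoxyphenyl)oxolan-2-one
Product: 15 (4S,5R)-4-[(tert-butyldiphenylsilyloxy)methyl]-3-[(3,4-dimethoxyphenyl)(hydroxy)methyl]-5-(3,4,5-trimethoxyphenyl)oxolan-2-one as a mixture of epimers at C3 of the lactone and at the carbinol carbon, via boryl lactone 14 (not isolated)
Conditions: B2pin2, CuCl (5 mol%), Xantphos (5 mol%), t-BuONa (10 mol%), MeOH (2 equiv), THF, rt; then NaBO3·4H2O, THF/H2O, rt
Reagents that add atoms: sodium perborate (oxygen of the new hydroxyl), [Na+].[Na+].O[B-]1(O)OO[B-](O)(O)OO1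
Why: Copper-catalysed conjugate borylation: the monovalent copper boryl delivers boron to the β-carbon of the enoate (the benzylic carbon), methanol protonates the copper enolate, and perborate replaces boron by oxygen with retention without opening the lactone; the two new centres may form as mixtures because steps 7 and 8 renew both.

Step 7
Reactants: 15 (4S,5R)-4-[(tert-butyldiphenylsilyloxy)methyl]-3-[(3,4-dimethoxyphenyl)(hydroxy)methyl]-5-(3,4,5-trimethoxyphenyl)oxolan-2-one (epimer mixture)
Product: 16 (3S,4S,5R)-4-[(tert-butyldiphenylsilyloxy)methyl]-3-(3,4-dimethoxybenzoyl)-5-(3,4,5-trimethoxyphenyl)oxolan-2-one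
Conditions: Dess–Martin periodinane, CH2Cl2, 0 °C to rt
Reagents that add atoms: none
Why: Dess–Martin oxidation of the secondary benzylic alcohol gives the aryl ketone under near-neutral conditions; C4 of the target now lies between two carbonyls and equilibrates through the enol to the isomer with the aroyl group trans to the C3 substituent, so every stereoisomer of 15 should converge on one β-keto lactone.

Step 8
Reactants: 16 (3S,4S,5R)-4-[(tert-butyldiphenylsilyloxy)methyl]-3-(3,4-dimethoxybenzoyl)-5-(3,4,5-trimethoxyphenyl)oxolan-2-one
Product: 17 (3S,4S,5R)-4-[(tert-butyldiphenylsilyloxy)methyl]-3-[(S)-(3,4-dimethoxyphenyl)(hydroxy)methyl]-5-(3,4,5-trimethoxyphenyl)oxolan-2-one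
Conditions: Zn(BH4)2, Et2O/CH2Cl2, −78 to −20 °C
Reagents that add atoms: none
Why: Chelation-controlled reduction: zinc bridges the ketone and lactone carbonyl oxygens in a six-membered chelate and hydride enters the ketone from the side of the C4 hydrogen, not from the side of C3, which should give the (S)-carbinol (the syn β-hydroxy carbonyl pattern typical of zinc borohydride with α-substituted β-keto esters); the lactone is not reduced at this temperature.

Step 9
Reactants: 17 (3S,4S,5R)-4-[(tert-butyldiphenylsilyloxy)methyl]-3-[(S)-(3,4-dimethoxyphenyl)(hydroxy)methyl]-5-(3,4,5-trimethoxyphenyl)oxolan-2-one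
Product: 18 (1S,2R,3S,4R)-3-[(tert-butyldiphenylsilyloxy)methyl]-1-(3,4-dimethoxyphenyl)-2-(hydroxymethyl)-4-(3,4,5-trimethoxyphenyl)butane-1,4-diol
Conditions: LiAlH4, THF, 0 °C; H2O, aq. NaOH work-up
Reagents that add atoms: none
Why: Hydride reduction of the lactone to the 1,4-diol breaks only the acyl C–O bond, so C2 keeps its oxygen and configuration; the low temperature should hold the aluminium aldolate against retro-aldol cleavage and keep the silyl ether in place.

Step 10
Reactants: 18 (1S,2R,3S,4R)-3-[(tert-butyldiphenylsilyloxy)methyl]-1-(3,4-dimethoxyphenyl)-2-(hydroxymethyl)-4-(3,4,5-trimethoxyphenyl)butane-1,4-diol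
Product: 20 (S)-[(3R,4S,5R)-4-[(tert-butyldiphenylsilyloxy)methyl]-5-(3,4,5-trimethoxyphenyl)oxolan-3-yl](3,4-dimethoxyphenyl)methanol, via primary tosylate 19 (not isolated)
Conditions: TsCl (1.1 equiv), Et3N, DMAP (cat.), THF, 0 °C; then t-BuOK, 0 °C to rt
Reagents that add atoms: none
Why: The primary hydroxyl is the least hindered of the three and is sulfonylated selectively; on deprotonation the C2 alkoxide displaces the tosylate at C5 in a 5-exo-tet Williamson closure that touches no stereocentre, whereas the carbinol alkoxide could only close a four-membered ring and the second primary oxygen is blocked as its silyl ether.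

Step 11
Reactants: 20 (S)-[(3R,4S,5R)-4-[(tert-butyldiphenylsilyloxy)methyl]-5-(3,4,5-trimethoxyphenyl)oxolan-3-yl](3,4-dimethoxyphenyl)methanol
Product: 21 (S)-(3,4-dimethoxyphenyl)[(3R,4S,5R)-4-(hydroxymethyl)-5-(3,4,5-trimethoxyphenyl)oxolan-3-yl]methanol
Conditions: n-Bu4NF, THF, 0 °C to rt
Reagents that add atoms: none
Why: Fluoride cleaves the Si–O bond under non-acidic conditions, so neither benzylic C–O bond is at risk and no stereocentre is affected.

## Compound list

1 | tert-butyl(diphenyl)(prop-2-yn-1-yloxy)silane | C#CCO[Si](c1ccccc1)(c1ccccc1)C(C)(C)C | starting material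
2 | methyl chloroformate | COC(=O)Cl | starting material
3 | lithium acetylide of 1, [3-(tert-butyldiphenylsilyloxy)prop-1-yn-1-yl]lithium (not isolated) | [Li]C#CCO[Si](c1ccccc1)(c1ccccc1)C(C)(C)C | intermediate
4 | methyl 4-(tert-butyldiphenylsilyloxy)but-2-ynoate | COC(=O)C#CCO[Si](c1ccccc1)(c1ccccc1)C(C)(C)C | intermediate
5 | 2-(iodomethyl)-4,4,5,5-tetramethyl-1,3,2-dioxaborolane | ICB1OC(C)(C)C(C)(C)O1 | starting material
6 | methyl (E)-4-(tert-butyldiphenylsilyloxy)-2-(diisobutylalumanyl)but-2-enoate, Al cis to the vinyl H (not isolated) | COC(=O)/C([Al](CC(C)C)CC(C)C)=C\CO[Si](c1ccccc1)(c1ccccc1)C(C)(C)C | intermediate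
7 | methyl (Z)-4-(tert-butyldiphenylsilyloxy)-2-[(4,4,5,5-tetramethyl-1,3,2-dioxaborolan-2-yl)methyl]but-2-enoate | COC(=O)/C(CB1OC(C)(C)C(C)(C)O1)=C\CO[Si](c1ccccc1)(c1ccccc1)C(C)(C)C | intermediate
8 | 3,4,5-trimethoxybenzaldehyde | COc1cc(C=O)cc(OC)c1OC | starting material
9 | methyl (3S,4R)-3-[(tert-butyldiphenylsilyloxy)methyl]-2-methylidene-4-[(4,4,5,5-tetramethyl-1,3,2-dioxaborolan-2-yl)oxy]-4-(3,4,5-trimethoxyphenyl)butanoate (not isolated) | COC(=O)C(=C)[C@@H](CO[Si](c1ccccc1)(c1ccccc1)C(C)(C)C)[C@@H](OB1OC(C)(C)C(C)(C)O1)c1cc(OC)c(OC)c(OC)c1 | intermediate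
10 | (4S,5R)-4-[(tert-butyldiphenylsilyloxy)methyl]-3-methylidene-5-(3,4,5-trimethoxyphenyl)oxolan-2-one | C=C1C(=O)O[C@@H](c2cc(OC)c(OC)c(OC)c2)[C@@H]1CO[Si](c3ccccc3)(c4ccccc4)C(C)(C)C | intermediate
11 | 3,4-dimethoxyaniline | Nc1ccc(OC)c(OC)c1 | starting material
12 | 3,4-dimethoxybenzenediazonium tetrafluoroborate | COc1ccc([N+]#N)cc1OC.F[B-](F)(F)F | intermediate
13 | (3E,4S,5R)-4-[(tert-butyldiphenylsilyloxy)methyl]-3-[(3,4-dimethoxyphenyl)methylidene]-5-(3,4,5-trimethoxyphenyl)oxolan-2-one | COc1ccc(/C=C2/C(=O)O[C@@H](c3cc(OC)c(OC)c(OC)c3)[C@@H]2CO[Si](c4ccccc4)(c5ccccc5)C(C)(C)C)cc1OC | intermediate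
14 | (4S,5R)-4-[(tert-butyldiphenylsilyloxy)methyl]-3-[(3,4-dimethoxyphenyl)(4,4,5,5-tetramethyl-1,3,2-dioxaborolan-2-yl)methyl]-5-(3,4,5-trimethoxyphenyl)oxolan-2-one, epimers at C3 and at the boron-bearing carbon (not isolated) | COc1ccc(C(B6OC(C)(C)C(C)(C)O6)C2C(=O)O[C@@H](c3cc(OC)c(OC)c(OC)c3)[C@@H]2CO[Si](c4ccccc4)(c5ccccc5)C(C)(C)C)cc1OC | intermediate
15 | (4S,5R)-4-[(tert-butyldiphenylsilyloxy)methyl]-3-[(3,4-dimethoxyphenyl)(hydroxy)methyl]-5-(3,4,5-trimethoxyphenyl)oxolan-2-one, epimers at C3 and at the carbinol carbon | COc1ccc(C(O)C2C(=O)O[C@@H](c3cc(OC)c(OC)c(OC)c3)[C@@H]2CO[Si](c4ccccc4)(c5ccccc5)C(C)(C)C)cc1OC | intermediate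
16 | (3S,4S,5R)-4-[(tert-butyldiphenylsilyloxy)methyl]-3-(3,4-dimethoxybenzoyl)-5-(3,4,5-trimethoxyphenyl)oxolan-2-one | COc1ccc(C(=O)[C@H]2C(=O)O[C@@H](c3cc(OC)c(OC)c(OC)c3)[C@@H]2CO[Si](c4ccccc4)(c5ccccc5)C(C)(C)C)cc1OC | intermediate
17 | (3S,4S,5R)-4-[(tert-butyldiphenylsilyloxy)methyl]-3-[(S)-(3,4-dimethoxyphenyl)(hydroxy)methyl]-5-(3,4,5-trimethoxyphenyl)oxolan-2-one | COc1ccc([C@@H](O)[C@H]2C(=O)O[C@@H](c3cc(OC)c(OC)c(OC)c3)[C@@H]2CO[Si](c4ccccc4)(c5ccccc5)C(C)(C)C)cc1OC | intermediate
18 | (1S,2R,3S,4R)-3-[(tert-butyldiphenylsilyloxy)methyl]-1-(3,4-dimethoxyphenyl)-2-(hydroxymethyl)-4-(3,4,5-trimethoxyphenyl)butane-1,4-diol | COc1ccc([C@@H](O)[C@@H](CO)[C@@H](CO[Si](c4ccccc4)(c5ccccc5)C(C)(C)C)[C@@H](O)c3cc(OC)c(OC)c(OC)c3)cc1OC | intermediate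
19 | (2R,3S)-4-(tert-butyldiphenylsilyloxy)-2-[(S)-(3,4-dimethoxyphenyl)(hydroxy)methyl]-3-[(R)-hydroxy(3,4,5-trimethoxyphenyl)methyl]butyl 4-methylbenzenesulfonate (not isolated) | COc1ccc([C@@H](O)[C@@H](COS(=O)(=O)c6ccc(C)cc6)[C@@H](CO[Si](c4ccccc4)(c5ccccc5)C(C)(C)C)[C@@H](O)c3cc(OC)c(OC)c(OC)c3)cc1OC | intermediate
20 | (S)-[(3R,4S,5R)-4-[(tert-butyldiphenylsilyloxy)methyl]-5-(3,4,5-trimethoxyphenyl)oxolan-3-yl](3,4-dimethoxyphenyl)methanol | COc1ccc([C@@H](O)[C@H]2CO[C@@H](c3cc(OC)c(OC)c(OC)c3)[C@@H]2CO[Si](c4ccccc4)(c5ccccc5)C(C)(C)C)cc1OC | intermediate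
21 | (S)-(3,4-dimethoxyphenyl)[(3R,4S,5R)-4-(hydroxymethyl)-5-(3,4,5-trimethoxyphenyl)oxolan-3-yl]methanol | COc1ccc([C@@H](O)[C@H]2CO[C@@H](c3cc(OC)c(OC)c(OC)c3)[C@@H]2CO)cc1OC | target

## Step count and least certain steps

Total: 11 steps. Longest linear sequence: 10 steps (1 → 4 → 7 → 10 → 13 → 15 → 16 → 17 → 18 → 20 → 21). Step 4 is a one-step side branch.

Step 3 (key step). The most likely failure is poor control of the aldehyde face. The ester lowers the nucleophilicity of the boronate and the aldehyde is electron-rich, so turnover through the acid-bound chair may be slow and a less organised pathway may compete. Incomplete lactonisation is a lesser concern. The fallback moves the control element into the reagent. It sets out from 1, which is lithiated and acylated with 8-phenylmenthyl chloroformate, of the handedness that delivers (4S,5R)-10, to give 5-methyl-2-(2-phenylpropan-2-yl)cyclohexyl 4-(tert-butyldiphenylsilyloxy)but-2-ynoate F1. Hydroalumination and alkylation with 5 as in step 2 give the corresponding (Z)-allylboronate, 5-methyl-2-(2-phenylpropan-2-yl)cyclohexyl (Z)-4-(tert-butyldiphenylsilyloxy)-2-[(4,4,5,5-tetramethyl-1,3,2-dioxaborolan-2-yl)methyl]but-2-enoate F2. Its addition to 8 (Sc(OTf)3, toluene, low temperature, then acid) is steered by the phenyl group of the auxiliary, which shields one face of the allyl unit, and lactonisation expels the auxiliary. The fallback comes back at 10. The sense of induction would have to be checked on the first run.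

Step 5. After carbopalladation the palladium on C4 also has a syn hydrogen on C3. β-Hydride elimination into the ring, or later palladium hydride-mediated migration of the double bond into the ring, would give a butenolide and erase the C3 stereocentre. The fallback replaces the Heck manifold by olefin cross-metathesis. It sets out from 10, which is treated with 3,4-dimethoxystyrene and the second-generation Hoveyda–Grubbs catalyst RuCl2(H2IMes)(=CH–C6H4-2-Oi-Pr) in CH2Cl2 at 40 °C, with 2,6-dichloro-1,4-benzoquinone to suppress isomerisation. It comes back at 13 (no new compound: F0).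

Step 6. Borylcupration may be slow on this hindered trisubstituted enoate with an electron-rich β-aryl group. During a long reaction time the alkoxide could deprotonate C3 vinylogously and move the double bond into the ring. The fallback installs the oxygen electrophilically. It sets out from 13, which is epoxidised with dimethyldioxirane in acetone to the spiro-epoxide (6R,7S)-7-[(tert-butyldiphenylsilyloxy)methyl]-2-(3,4-dimethoxyphenyl)-6-(3,4,5-trimethoxyphenyl)-1,5-dioxaspiro[2.4]heptan-4-one F3. Reductive cleavage of the Cα–O bond with SmI2 in THF/MeOH at −78 °C gives the β-hydroxy lactone, and the fallback comes back at 15.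

Step 8. If chelation is incomplete, hydride delivery through an open Felkin-type arrangement would give the epimeric carbinol. The fallback changes from substrate to catalyst control. It sets out from 16, which is reduced by asymmetric transfer hydrogenation with RuCl(p-cymene)[(S,S)-TsDPEN] and HCO2H/Et3N. The aryl/alkyl discrimination of this catalyst should give the (S)-carbinol while C4 stays trans by equilibration. It comes back at 17 (no new compound: F0).

Step 10. Sulfonylation may not be fully selective for the primary hydroxyl. Once the carbinol alkoxide is formed next to the tosylate, Grob-type fragmentation or oxetane closure can compete with the 5-exo closure, and a strong base may move the silyl group. The fallback removes the carbinol hydroxyl from play: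
- It sets out from 17, which is silylated (Et3SiOTf, 2,6-lutidine) to (3S,4S,5R)-4-[(tert-butyldiphenylsilyloxy)methyl]-3-[(S)-(3,4-dimethoxyphenyl)(triethylsilyloxy)methyl]-5-(3,4,5-trimethoxyphenyl)oxolan-2-one F4.
- LiAlH4 gives (1R,2S,3R)-2-[(tert-butyldiphenylsilyloxy)methyl]-3-[(S)-(3,4-dimethoxyphenyl)(triethylsilyloxy)methyl]-1-(3,4,5-trimethoxyphenyl)butane-1,4-diol F5.
- Mitsunobu cyclodehydration (PPh3, diisopropyl azodicarboxylate, THF) activates the primary hydroxyl and closes the ring with retention at C2 to tert-butyl{[(2R,3S,4R)-4-[(S)-(3,4-dimethoxyphenyl)(triethylsilyloxy)methyl]-2-(3,4,5-trimethoxyphenyl)oxolan-3-yl]methoxy}diphenylsilane F6.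
- n-Bu4NF removes both silyl groups, and the fallback comes back at 21.

## Further compounds

F1 | step 3 | 5-methyl-2-(2-phenylpropan-2-yl)cyclohexyl 4-(tert-butyldiphenylsilyloxy)but-2-ynoate (one enantiomer; 8-phenylmenthyl stereocentres left unspecified in the SMILES of F1 and F2) | CC(C)(C)[Si](c2ccccc2)(c3ccccc3)OCC#CC(=O)OC1C(C(C)(C)c4ccccc4)CCC(C)C1
F2 | step 3 | 5-methyl-2-(2-phenylpropan-2-yl)cyclohexyl (Z)-4-(tert-butyldiphenylsilyloxy)-2-[(4,4,5,5-tetramethyl-1,3,2-dioxaborolan-2-yl)methyl]but-2-enoate | CC(C)(C)[Si](c2ccccc2)(c3ccccc3)OC/C=C(/CB5OC(C)(C)C(C)(C)O5)C(=O)OC1C(C(C)(C)c4ccccc4)CCC(C)C1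
F0 | step 5 | none | none
F3 | step 6 | (6R,7S)-7-[(tert-butyldiphenylsilyloxy)methyl]-2-(3,4-dimethoxyphenyl)-6-(3,4,5-trimethoxyphenyl)-1,5-dioxaspiro[2.4]heptan-4-one, epoxide diastereomers | COc1ccc(C2OC23C(=O)O[C@@H](c4cc(OC)c(OC)c(OC)c4)[C@@H]3CO[Si](c5ccccc5)(c6ccccc6)C(C)(C)C)cc1OC
F0 | step 8 | none | none
F4 | step 10 | (3S,4S,5R)-4-[(tert-butyldiphenylsilyloxy)methyl]-3-[(S)-(3,4-dimethoxyphenyl)(triethylsilyloxy)methyl]-5-(3,4,5-trimethoxyphenyl)oxolan-2-one | COc1ccc([C@@H](O[Si](CC)(CC)CC)[C@H]2C(=O)O[C@@H](c3cc(OC)c(OC)c(OC)c3)[C@@H]2CO[Si](c4ccccc4)(c5ccccc5)C(C)(C)C)cc1OC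
F5 | step 10 | (1R,2S,3R)-2-[(tert-butyldiphenylsilyloxy)methyl]-3-[(S)-(3,4-dimethoxyphenyl)(triethylsilyloxy)methyl]-1-(3,4,5-trimethoxyphenyl)butane-1,4-diol | COc1ccc([C@@H](O[Si](CC)(CC)CC)[C@@H](CO)[C@@H](CO[Si](c4ccccc4)(c5ccccc5)C(C)(C)C)[C@@H](O)c3cc(OC)c(OC)c(OC)c3)cc1OC
F6 | step 10 | tert-butyl{[(2R,3S,4R)-4-[(S)-(3,4-dimethoxyphenyl)(triethylsilyloxy)methyl]-2-(3,4,5-trimethoxyphenyl)oxolan-3-yl]methoxy}diphenylsilane | COc1ccc([C@@H](O[Si](CC)(CC)CC)[C@H]2CO[C@@H](c3cc(OC)c(OC)c(OC)c3)[C@@H]2CO[Si](c4ccccc4)(c5ccccc5)C(C)(C)C)cc1OC
A1 | alternative 1 | ethyl (3R)-3-[2-(3,4-dimethoxyphenyl)-2-oxoethoxy]-3-(3,4,5-trimethoxyphenyl)propanoate | CCOC(=O)C[C@@H](OCC(=O)c1ccc(OC)c(OC)c1)c1cc(OC)c(OC)c(OC)c1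
A2 | alternative 1 | ethyl (2R,3R,4R)-4-(3,4-dimethoxybenzoyl)-2-(3,4,5-trimethoxyphenyl)oxolane-3-carboxylate (all-trans) | COc1ccc(C(=O)[C@H]2CO[C@@H](c3cc(OC)c(OC)c(OC)c3)[C@@H]2C(=O)OCC)cc1OC
A3 | alternative 2 | (R)-1-(3,4,5-trimethoxyphenyl)prop-2-en-1-ol | C=C[C@@H](O)c1cc(OC)c(OC)c(OC)c1
A4 | alternative 2 | tert-butyl 2-(3,4-dimethoxybenzoyl)prop-2-enoate | C=C(C(=O)OC(C)(C)C)C(=O)c1ccc(OC)c(OC)c1
A5 | alternative 2 | tert-butyl (4S,5R)-3-(3,4-dimethoxybenzoyl)-4-{[(2,2,6,6-tetramethylpiperidin-1-yl)oxy]methyl}-5-(3,4,5-trimethoxyphenyl)oxolane-3-carboxylate, 4,5-trans, epimers at C3 | COc1ccc(C(=O)C2(C(=O)OC(C)(C)C)CO[C@@H](c3cc(OC)c(OC)c(OC)c3)[C@@H]2CON4C(C)(C)CCCC4(C)C)cc1OC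
A6 | alternative 3 | (E)-3-(3,4,5-trimethoxyphenyl)prop-2-enal | COc1cc(/C=C/C=O)cc(OC)c1OC
A7 | alternative 3 | (E)-3-(3,4-dimethoxyphenyl)-3-nitroprop-2-en-1-ol | OC/C=C(\c1ccc(OC)c(OC)c1)[N+](=O)[O-]
A8 | alternative 3 | (2R,3R,4S)-4-[(3,4-dimethoxyphenyl)(nitro)methyl]-2-(3,4,5-trimethoxyphenyl)oxolane-3-carbaldehyde, epimers at the nitro carbon | COc1ccc(C([N+](=O)[O-])[C@H]2CO[C@@H](c3cc(OC)c(OC)c(OC)c3)[C@@H]2C=O)cc1OC
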